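It is tempting to think that a flask with little starting material protects its target, but starting material cancels from the balance that sets how high target can rise.

    starting material + reagent + catalyst → catalyst + target (k1 = 55.4 M⁻² min⁻¹)
    starting material + target → side product (k2 = 0.298 M⁻¹ min⁻¹)
    gas ⇌ reagent, rate k3*(csat - [reagent]) (k3 = 0.186 min⁻¹, csat = 21 mM)
    second substrate + reagent + catalyst → catalyst + second product (k4 = 101 M⁻² min⁻¹)

| setting | Wednesday's | Friday's | Monday's | Sunday's |
|---|---|---|---|---|
| starting material | 0.20 M (in portions, 3, over 5.0 h) | 0.20 M (fed, over 5.0 h) | 0.20 M | 0.20 M |
| second substrate | 1.00 equiv | 1.00 equiv | 1.00 equiv (fed, over 5.0 h) | 1.00 equiv |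
| gas | 21 mM (held) | 21 mM (held) | 21 mM (held) | 21 mM (held) |
| catalyst | 10 mol% | 10 mol% | 10 mol% | 10 mol% |
| time | 6.0 h | 6.0 h | 6.0 h | 6.0 h |
| remark | first portion at the start, last at 5.0 h | all else is in the flask from the start; the feed brings no volume worth counting | all else is in the flask from the start; the feed brings no volume worth counting | everything together at the start |

- percent here means starting material units held: one side product counts as two
- at the start none of reagent is dissolved
- run time (Wednesday's): 6.0 h

* the flask with the highest amount of target, in percent of the starting material charged ("all alike" if they lie within 1.5 percentage points) (Wednesday's / Friday's / Monday's / Sunday's / all alike)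
* final target, as a percentage of the starting material charged, in Wednesday's
* final target, as a percentage of the starting material charged, in Friday's
* final target, as a percentage of the starting material charged, in Monday's
* final target, as a percentage of the starting material charged, in Sunday's

**Target ceiling.** Starting material multiplies both the making and the loss of target, so target stops rising where the making constant times catalyst times reagent equals the loss constant times target. With reagent at saturation, as a fraction of the charge, that gives 39.0%: the target ceiling, proportional to reagent and to catalyst loading.

**Both ends.** At the start of Sunday's, taking reagent as quasi-steady, uptake balances both consuming steps at 4.81 mM, so the ceiling opens at 8.95%. At equal concentrations second substrate takes reagent faster than starting material does, and as it is consumed the ceiling climbs towards the saturated end.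

**Bench note.** I join the ends by asking when starting material enters. I expect Friday's feed to deliver most of it at a high ceiling, and Sunday's to spend it low. I rank Friday's, Wednesday's, Monday's, Sunday's, all below the saturated ceiling. Do not touch the catalyst loading: the ceiling is proportional to it.

**The forecast.** It gives 27%, 29.5%, 22% and 21% for Wednesday's, Friday's, Monday's and Sunday's, and picks Friday's. Its ground is the same ceiling: it has target levelling off near 3.7 times reagent, and with A the starting material and T the target it says “high A alongside T is wasteful”. Its figures go beyond my bounds.

**What held.** The flasks give 27.1%, 28.7%, 22.8% and 20.7% in that order, so Friday's leads, by 1.6 percentage points over Wednesday's, barely above the margin. Without the loss step, Sunday's target goes from 20.7% to 99.7%, so that step is the main reason target falls short in Sunday's. At the end of Friday's feed, reagent at 0.0189 M sets the ceiling at 35.2%, and target stands lower, at 27.7%. In Sunday's read at 1.5 h, reagent at 0.0103 M sets it at 19.1%, and target stands lower, at 14.0%.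

The numbers are made up; what happens was integrated by code.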